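If the flask is to be read at 40 min, 80 min and 160 min, the meeting had one question: when does G overtake L? Tuesday's, Monday's and Friday's share a recipe and differ in time.

| setting | ochre | green | grey | Tuesday's | Monday's | Friday's |
|---|---|---|---|---|---|---|
| D | 0.22 M | 0.22 M | 0.44 M | 0.22 M | 0.22 M | 0.22 M |
| J | 1.7 equiv | 2.6 equiv | 1.2 equiv | 1.20 equiv | 1.20 equiv | 1.20 equiv |
| Z | 4 equiv | 4 equiv | 4 equiv | 4.00 equiv | 4.00 equiv | 4.00 equiv |
| remark | run made earlier | run made earlier | run made earlier |  |  |  |
| time |  |  |  | 40 min | 80 min | 160 min |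

| run | time / min | L / % | G / % | D / % | X / % |
|---|---|---|---|---|---|
| ochre | 6.00 | 16.3 | 0 | 83.0 | 0.1 |
| ochre | 12.0 | 28.5 | 1.1 | 70.7 | 0 |
| ochre | 20.0 | 38.9 | 2.5 | 58.7 | 0.1 |
| ochre | 25.0 | 42.6 | 5.1 | 52.5 | 0.4 |
| ochre | 30.0 | 45.7 | 7.1 | 47.5 | 0.2 |
| green | 2.50 | 7.9 | 0.3 | 92.5 | 0 |
| green | 5.00 | 13.7 | 0.4 | 85.8 | 0.2 |
| green | 10.0 | 23.8 | 0.8 | 75.9 | 0.3 |
| green | 15.0 | 30.3 | 2.2 | 67.6 | 0.1 |
| green | 30.0 | 39.5 | 9.0 | 50.9 | 0.2 |
| grey | 2.50 | 14.4 | 0.5 | 85.5 | 0 |
| grey | 5.00 | 25.6 | 0.8 | 74.2 | 0.1 |
| grey | 10.0 | 40.6 | 2.4 | 57.1 | 0.3 |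
| grey | 15.0 | 49.5 | 6.0 | 45.4 | 0.4 |
| grey | 30.0 | 56.0 | 18.9 | 24.5 | 0.7 |

(each reading ± 0.3 percentage points)

- which of these there is most of at the end, counted by the D in it, Tuesday's (X / G / D / L)
- which of these there is most of at the end, counted by the D in it, Monday's (X / G / D / L)
- which of these there is most of at the end, counted by the D in it, Friday's (X / G / D / L)
- amount of the one of these that there is most of at the end, in percent of the D charged, Tuesday's
- amount of the one of these that there is most of at the end, in percent of the D charged, Monday's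
- amount of the one of these that there is most of at the end, in percent of the D charged, Friday's

- the analysis behind the earlier runs scatters by 0.3 percentage points, standard deviation

**Minutes.** The first speaker pointed out that G lags in the ochre run. She proposed the hand-over rate h, the rise of G and X per minute divided by the mean L over the same interval, a pseudo-first-order constant for L read from the runs. The ochre run reads 0.00556 min⁻¹ from 12.0 min to 20.0 min and 0.0111 min⁻¹ from 20.0 min to 30.0 min, twice as much. The hand-over rate h is this later reading.

The second speaker added the last intervals of the other runs: green reads 0.0132 min⁻¹ and grey 0.0167 min⁻¹. The meeting kept the ochre reading, since ochre has this flask's D and, of the two runs at that D, the J nearer to it.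

The zero of the scale was agreed as the even split. With the feed from D over, L halves in 62.4 min, and that is the time at which L and what it has given stand equal.

My own reckoning holds h at the ochre reading. With L near 50%, the 40.0 min after Tuesday's add 22 percentage points. On the forecast's 9 of G that makes 31.2% of G and X on Monday's, where the forecast has 36 of G. With the forecast's 23 of D, that leaves L ahead on Monday's. Then 1.28 lives pass before Friday's, so G should lead there.

The forecast says L 50%, L 41% and G 63%, on the ground that G's rise “suggests something builds up and promotes the step”.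

**Result.** The flask gives L 53.8% on Tuesday's, L 54.2% on Monday's and G 46.3% on Friday's.

    D + Z → L (k = 6.29 × 10⁻⁴ L mol⁻¹ s⁻¹)
    Z + J → E (k = 8.41 × 10⁻⁴ L mol⁻¹ s⁻¹)
    L + E → G (k = 7.91 × 10⁻⁴ L mol⁻¹ s⁻¹)
    G → X (k = 4.29 × 10⁻⁵ s⁻¹)

On these values h is 0.00874 min⁻¹ from Tuesday's to Monday's, less than the ochre reading, and 0.00746 min⁻¹ from Monday's to Friday's, less again. In the scheme h stands for k3 times E, and E is 0.176 M on Monday's and 0.136 M on Friday's, with J at 1.70% of its charge. Carried at the latest h to the neighbour flask, Monday's left until 3.0 h, the reckoning puts G and X at 62.1%. That flask holds 60.9% of them, with G at 48.5% against L at 35.6%.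

(The numbers in the tables were generated by integration with made-up constants, and the scatter is random.)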